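**Plan**
1. The target is read as a polyketide-type resorcinol: the side chain sits on the one ring carbon that is 1,3 to both C–OH carbons, and its ketone is β to the ring.
2. Retrosynthesis first unmasks the ketone from a dioxolane, then reopens the arene by cutting the ring bond between one C–OH carbon and the CH carbon that lies between the two C–OH carbons (retro-Claisen). This maps the benzene ring onto a 6-methyl-2H-pyran-2-one: C2 and C6 become the two C–OH carbons, the 6-methyl carbon becomes the CH between them, and C4 becomes the substituted carbon.
3. The dioxolane is taken back to an alkyne, and the exocyclic bond between the future CH2 carbon and C4 is cut last, giving heptadec-1-yne and 4-bromo-6-methyl-2H-pyran-2-one.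
4. Forward: the C17 chain is joined to C4 of the pyranone (step 1), the alkyne becomes the masked ketone (step 2), and methoxide turns the pyranone ring into the benzene ring, followed by release of the ketone (step 3). The benzene ring, the only ring of the target, arises last.
5. The target has no stereocentre and no configured double bond. All selectivity is regiochemical and is fixed by the positions of C2, C4 and C6 in the pyranone.
6. No phenol protecting group is used; the only helper is the dioxolane, removed in the last operation.

Key step: step 1

Remark: compounds 1 (the bromide of triacetic acid lactone) and 2 are taken as commercial.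

**Step 1**
Reactants: 1 4-bromo-6-methyl-2H-pyran-2-one; 2 heptadec-1-yne
Product: 3 4-(heptadec-1-yn-1-yl)-6-methyl-2H-pyran-2-one
Conditions: PdCl2(PPh3)2 (3 mol %), CuI (5 mol %), Et3N (3 equiv), MeCN, 25 to 50 °C
Reagents that add atoms: none
Why: Zerovalent palladium inserts into the C4–Br bond of 1, a vinylogous acyl bromide that is more reactive than an aryl bromide; the copper acetylide of 2 transmetalates and reductive elimination joins the sp carbon to C4 (Sonogashira coupling, a reaction type established on 4-halo-2-pyranones). No ring is closed and no stereocentre is formed. The step needs substitution at C4 without attack on the lactone carbonyl C2 or on C6 and without deprotonation of the 6-methyl group; the hindered base Et3N and the neutral organocopper nucleophile should secure this, where a ketone enolate would not. The coupling also fixes the regiochemistry of all that follows: C4 is 1,3 to both C2 and C6, the carbons that will carry the phenolic oxygens, and the alkyne carbon bound to C4 must become the CH2 group because the pyranone polarises the triple bond towards attack at the distal carbon.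

**Step 2**
Reactants: 3 4-(heptadec-1-yn-1-yl)-6-methyl-2H-pyran-2-one
Product: 4 6-methyl-4-[(2-pentadecyl-1,3-dioxolan-2-yl)methyl]-2H-pyran-2-one
Conditions: (Ph3P)AuCl (3 mol %), AgOTf (3 mol %), ethane-1,2-diol (5 equiv), toluene, 80 °C
Reagents that add atoms: ethane-1,2-diol, OCCO
Why: Monovalent gold activates the alkyne, the first hydroxyl adds at the distal carbon (conjugated 1,6 to the lactone carbonyl and bearing the alkyl chain) and the second hydroxyl closes the dioxolane on the resulting enol ether (gold-catalysed double hydroalkoxylation of an alkyne to a cyclic ketal), so the future ketone is placed β to the ring and masked in one operation.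

**Step 3**
Reactants: 4 6-methyl-4-[(2-pentadecyl-1,3-dioxolan-2-yl)methyl]-2H-pyran-2-one
Product: 7 1-(3,5-dihydroxyphenyl)heptadecan-2-one, via ring-opened methyl keto ester 5 (not isolated), via dioxolane-protected resorcinol 6 (not isolated)
Conditions: NaOMe (4 equiv), MeOH–THF, 65 °C; then 2 M aq. HCl, THF, 40 °C
Reagents that add atoms: sodium methoxide, [Na+].[O-]C (its methoxy group is held only by intermediate 5); water, O
Why: Proposed new method: methoxide should open the enol lactone at C2 to keto ester 5, in which the former ring double bond holds the ester carbon and the acetonyl arm cis, so that the methyl ketone enolate (the former 6-methyl carbon) can attack the ester in a 6-exo-trig Claisen (Dieckmann-type) closure, loss of methoxide giving a cyclohexenedione that tautomerises irreversibly to resorcinolate 6, while the ketal leaves no second ketone for a competing aldol closure; the closest known reaction types are the base-mediated rearrangement of enol lactones to cyclic 1,3-diketones and the Claisen cyclisation of 5-oxohexanoates to cyclohexane-1,3-diones, and aqueous acid finally hydrolyses the dioxolane to the ketone.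

**Compound list**
1 | 4-bromo-6-methyl-2H-pyran-2-one | CC1=CC(Br)=CC(=O)O1 | starting material
2 | heptadec-1-yne | CCCCCCCCCCCCCCCC#C | starting material
3 | 4-(heptadec-1-yn-1-yl)-6-methyl-2H-pyran-2-one | CCCCCCCCCCCCCCCC#CC1=CC(=O)OC(C)=C1 | intermediate
4 | 6-methyl-4-[(2-pentadecyl-1,3-dioxolan-2-yl)methyl]-2H-pyran-2-one | CCCCCCCCCCCCCCCC1(CC2=CC(=O)OC(C)=C2)OCCO1 | intermediate
5 | methyl (2E)-5-oxo-3-[(2-pentadecyl-1,3-dioxolan-2-yl)methyl]hex-2-enoate (ester carbon and acetonyl arm cis) | COC(=O)/C=C(\CC(C)=O)CC1(CCCCCCCCCCCCCCC)OCCO1 | intermediate
6 | 5-[(2-pentadecyl-1,3-dioxolan-2-yl)methyl]benzene-1,3-diol | CCCCCCCCCCCCCCCC1(Cc2cc(O)cc(O)c2)OCCO1 | intermediate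
7 | 1-(3,5-dihydroxyphenyl)heptadecan-2-one | CCCCCCCCCCCCCCCC(=O)Cc1cc(O)cc(O)c1 | target

Total step count: 3. Longest linear sequence: 3.

**Steps most likely to fail**

Step 3 (Proposed new method). The ring-opened ester may be saponified, or may condense intermolecularly, faster than the methyl ketone enolate closes onto the ester, so that no arene forms. Fallback, known chemistry only: the arene is bought instead of made. Setting out from 2, gold-catalysed Markovnikov hydration ((Ph3P)AuCl, AgOTf, MeOH–H2O) should give heptadecan-2-one F1. Kinetic enolisation with LiN(i-Pr)2 at −78 °C and trapping with Me3SiCl should give the terminal silyl enol ether trimethyl[(heptadec-1-en-2-yl)oxy]silane F2. Palladium-catalysed arylation of F2 with 1-bromo-3,5-dimethoxybenzene (PdCl2[P(o-tol)3]2, Bu3SnF, toluene, reflux) should give 1-(3,5-dimethoxyphenyl)heptadecan-2-one F3. BBr3 in CH2Cl2 (−78 to 0 °C) removes both methyl ethers, and the route is rejoined at 7.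

Step 2. The second hydroalkoxylation may stall at the conjugated enol ether, or the oxygen may enter at the proximal alkyne carbon (loss of regiocontrol). Fallback: setting out from 3, metal-free 1,6-addition of pyrrolidine (EtOH, 25 °C) to the pyranone-polarised alkyne can only place nitrogen on the distal carbon and should give the enamine 6-methyl-4-[(1E)-2-(pyrrolidin-1-yl)heptadec-1-en-1-yl]-2H-pyran-2-one F4. Hydrolysis with aqueous acetic acid should give the ketone 6-methyl-4-(2-oxoheptadecyl)-2H-pyran-2-one F5. Ketalisation of F5 with ethane-1,2-diol and p-TsOH in benzene under Dean–Stark removal of water returns to the route at 4.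

Step 1. Oxidative homocoupling of the alkyne on copper (Glaser) and attack of the amine on the pyranone may erode the coupling. Fallback: setting out from 2, deprotonation with n-BuLi (THF, −78 °C) and transmetalation with ZnCl2 should give chloro(heptadec-1-yn-1-yl)zinc F6. Negishi coupling of F6 with 1 (Pd(PPh3)4, THF, 25 to 50 °C) forms the same bond in an amine-free and copper-free manifold and returns to the route at 3.

**Further compounds**
F1 | step 3 | heptadecan-2-one | CCCCCCCCCCCCCCCC(C)=O
F2 | step 3 | trimethyl[(heptadec-1-en-2-yl)oxy]silane | CCCCCCCCCCCCCCCC(=C)O[Si](C)(C)C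
F3 | step 3 | 1-(3,5-dimethoxyphenyl)heptadecan-2-one | CCCCCCCCCCCCCCCC(=O)Cc1cc(OC)cc(OC)c1
F4 | step 2 | 6-methyl-4-[(1E)-2-(pyrrolidin-1-yl)heptadec-1-en-1-yl]-2H-pyran-2-one | CCCCCCCCCCCCCCC/C(N1CCCC1)=C\C1=CC(=O)OC(C)=C1
F5 | step 2 | 6-methyl-4-(2-oxoheptadecyl)-2H-pyran-2-one | CCCCCCCCCCCCCCCC(=O)CC1=CC(=O)OC(C)=C1
F6 | step 1 | chloro(heptadec-1-yn-1-yl)zinc | CCCCCCCCCCCCCCCC#C[Zn]Cl
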